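In a one-step world, where electrophile + nucleophile gives target and the electrophile is the limiting reagent, c_electrophile decays with an exponent equal to a rate constant times mean c_nucleophile times time.

all flasks: electrophile 26 mM

| charge | nucleophile | remark | time |
|---|---|---|---|
| summer | 89 mM | run made earlier |  |
| midnight | 240 mM | run made earlier |  |
| alder | 78.0 mM |  | 1.5 h |
| elm | 160 mM |  | 1.5 h |

| run | time / min | electrophile / % | target / % |
|---|---|---|---|
| summer | 4.00 | 91 | 10 |
| summer | 6.00 | 88 | 9 |
| summer | 8.00 | 86 | 17 |
| summer | 12.0 | 79 | 20 |
| summer | 20.0 | 68 | 31 |
| summer | 30.0 | 60 | 44 |
| summer | 50.0 | 43 | 54 |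
| midnight | 2.50 | 88 | 15 |
| midnight | 6.00 | 75 | 27 |
| midnight | 12.0 | 51 | 41 |
| midnight | 20.0 | 36 | 65 |
| midnight | 25.0 | 28 | 73 |
| midnight | 40.0 | 13 | 85 |
| midnight | 50.0 | 10 | 93 |

(standard deviation of a reading: 1.5 percentage points)



- part of the electrophile that has reacted at the end, alder
- part of the electrophile that has reacted at the end, elm
- what raising the concentration of nucleophile from its lowest to its highest value here does to the part of the electrophile that has reacted (changes below 5 percentage points count as none) (no change / it falls / it rises)

1. I took mean c_nucleophile as the charge minus half the electrophile used, and the last readings gave 0.207 /M/min for summer and 0.202 /M/min for midnight. I carried their average, the mean-nucleophile rate constant of 0.204 /M/min, as a reading.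

2. With c_nucleophile held at its charge (pseudo-first-order), my reckoning gave 76.2 % for alder and 94.7 % for elm. With c_nucleophile lowered from the start by the whole electrophile charge, it gave 61.6 % and 91.5 %. The one-step flask lay between, since its c_nucleophile runs from the first level towards the second.

3. Replacing the curve by its mean, the charge minus half the electrophile charge, I committed to 69.7 % for alder and 93.3 % for elm, with half-widths of 7.3 percentage points and 1.6 points. The lower elm limit stood 15 points above the upper alder limit, so I expected a rise.

4. The forecast, holding that “the reaction is first order in each partner”, gave 72 % and 94 %, slightly above my means but inside both brackets, and said it rises.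

5. Alder gave 68.2 % and elm 92.5 %: it rises, by 24 points.

    electrophile + nucleophile → acid set free + target (k = 0.230 /M/min)
    nucleophile + acid set free ⇌ protonated nucleophile, settled at all times (K = 2000 /M)
    acid set free + target → side product (k = 0.410 /M/min)

In alder, the electrophile's half-life by the first step stretched from 0.64 h with the other concentrations as charged to 1.2 h at 1.50 h, about twice. Free nucleophile in alder by then stood at 42.8 mM, below the 52.0 mM of my lower level, beside 17.5 mM of protonated nucleophile. Averaging the charge and that end value, the carried constant gave 67.1 % for alder. A neighbour flask, alder with 20 mM of nucleophile and 41 % of it free at the end, reckoned the same way gave 22.8 %, and the simulation gave 23.4 %.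

The readings come from a simulation for an exercise; noise was put on by code.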